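- 3 questions hang on one decision: with 15 µM of enzyme and 8.0 µM of added ligand, is it worth leaving the flask for 2.5 h (cedar) instead of stopping at 1.2 h (alder)?

in all of them: substrate 0.20 M

| run | enzyme | added ligand | remark | time |
|---|---|---|---|---|
| Wednesday's | 21 µM | 8 µM | run made earlier |  |
| Tuesday's | 33 µM | 8 µM | run made earlier |  |
| cedar | 15 µM | 8.0 µM |  | 2.5 h |
| alder | 15 µM | 8.0 µM |  | 1.2 h |

| run | time / min | product / % | substrate / % |
|---|---|---|---|
| Wednesday's | 25.0 | 16.3 | 83.2 |
| Wednesday's | 50.0 | 26.6 | 73.6 |
| Wednesday's | 60.0 | 28.3 | 71.2 |
| Wednesday's | 90.0 | 37.0 | 63.7 |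
| Tuesday's | 8.00 | 11.8 | 88.4 |
| Tuesday's | 15.0 | 20.5 | 78.1 |
| Tuesday's | 40.0 | 43.1 | 55.6 |
| Tuesday's | 90.0 | 63.5 | 36.4 |

(standard deviation of a reading: 0.5 percentage points)

- the winner by amount of product, in percent of the substrate charged; "neither" if no more than 2 percentage points parts them (cedar / alder / neither)
- how much product is there at the end, in percent of the substrate charged: cedar
- how much product is there at the end, in percent of the substrate charged: alder

- the numbers in the tables scatter with a standard deviation of 0.5 percentage points

- Measure progress as the reach, the natural log of c(substrate) at the charge over c(substrate) now; a steady first-order decay makes it a straight line in time.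
- Read how fast the activity fades. Wednesday's reach climbs at 0.00736 /min up to its first reading, but at 0.00361 /min between 50.0 min and 90.0 min, so it bends.
- Take that fall as exponential. The two rates stand 57.5 min apart, which gives a time constant τ of 80.8 min; the same step on Tuesday's run gives 86.4 min.
- Now ask where the curve is heading. Dividing Wednesday's reach at 90.0 min by 1 − exp(−t/τ) gives a reach scale of 0.671, though cedar's time lies beyond any reading.
- Scale it to the new charge. At 90.0 min, Tuesday's reach is 2.24 times Wednesday's, while its enzyme is 1.57 times as much. Assume a tight-binding titration, the ligand holding its own amount of enzyme, and the ratio becomes 1.92: nearer, still short.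
- That gives the reach scale of cedar and alder, which share this charge: the reach the fitted curve tends to, 0.362.
- My reckoning puts cedar at 26.3% and alder at 19.2%, a gap of 7.1 points, wider than the margin of 2 points, so leave the flask.
- The forecast, arguing “The decay therefore follows time, not product”, names cedar too, but with lower figures than mine: 24% and 17%.
- The simulation gives cedar: cedar holds 28.2% of product and alder 18.8%, so my cedar figure stands 1.9 points low.

    substrate + enzyme → product + enzyme, rate k1*[substrate]*[enzyme]/(1 + ([substrate]/Km1) + ([substrate]/Ksi1)^2) (0.322 M, 0.103 M, k = 57.4 /M/s)
    enzyme ⇌ dormant form (K = 3.07, k = 3.80 × 10⁻⁴ /s)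
    enzyme + added ligand ⇌ idle complex, settled at all times (K = 4.35 × 10⁶ /M)
    enzyme + product → spent catalyst (k = 0.00284 /M/s)

- Run the same curve on the neighbouring flask, cedar's charge read at 1.0 h. With τ of 80.8 min, the curve has covered 52.4% of the reach scale 0.362, a reach of 0.190, which means 17.3% product. That flask holds 16.9% of product. At that moment the idle complex holds 48.8% of the catalyst charged, which is 7.32 µM of enzyme against the 8.0 µM of added ligand charged.

The numbers in the tables were generated by integration on assumed constants, and the scatter is random.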